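## Retrosynthetic overview
- Sophoranone is the (2S)-flavanone. The only ring built after the two aromatic fragments are joined is the pyranone (C) ring. It is closed by an enantioselective intramolecular oxa-Michael addition of a 2'-hydroxychalcone, after which the 7-OMOM group is removed (steps 13–14).
- The chalcone comes from a late Claisen–Schmidt coupling of two similarly sized fragments: acetophenone **10** (A ring, 8-prenyl, 7-OMOM) and aldehyde **18** (B ring, 3,5-diprenyl-4-hydroxy) (step 12).
- Each prenyl group is made by the same two-step sequence: Claisen rearrangement of an allyl aryl ether, then cross-metathesis with 2-methyl-2-butene. This gives a normal prenyl group, which a Claisen rearrangement of a prenyl ether cannot.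
- **10** is built from resorcinol in 5 steps. **18** is built from 4-bromophenol in 6 steps (double Claisen, cross-metathesis, Br/Li formylation).

Of the pseudo-enantiomeric quinidine- and quinine-derived bifunctional squaramides, step 13 uses the one that gives the (2S) enantiomer. One calibration run settles the choice.

## Forward route

**Step 1**
Reactants: 1 resorcinol; 2 acetic acid
Product: 3 2,4-dihydroxyacetophenone
Conditions: BF3·OEt2, 90 °C, 3 h
Reagents that add atoms: acetic acid (2), CC(=O)O
Why: Friedel–Crafts C-acylation at the ring position para to one OH and ortho to the other; the product is stabilised by a chelated 2-OH···O=C. No stereocentre.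

**Step 2**
Reactants: 3; 4 allyl bromide
Product: 5 4-allyloxy-2-hydroxyacetophenone
Conditions: K2CO3, acetone, reflux, 12 h
Reagents that add atoms: allyl bromide (4), C=CCBr
Why: Williamson O-alkylation is selective for the more acidic, non-chelated 4-OH; the 2-OH is locked in a hydrogen bond with the ketone. No stereocentre.

**Step 3**
Reactants: 5
Product: 6 3-allyl-2,4-dihydroxyacetophenone
Conditions: PhNEt2, 210 °C (sealed tube or microwave), 2 h
Reagents that add atoms: none
Why: aromatic Claisen rearrangement [3,3]. It goes mainly to C3, between the two oxygens, as in 7-allyloxychromones, which give the 8-allyl product. The minor C5 isomer is removed by chromatography.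

**Step 4**
Reactants: 6; 7 chloromethyl methyl ether (MOMCl)
Product: 8 1-[3-allyl-2-hydroxy-4-(methoxymethoxy)phenyl]ethanone
Conditions: MOMCl, iPr2NEt, CH2Cl2, 0 °C → rt, 3 h
Reagents that add atoms: MOMCl (7), COCCl
Why: MOM protection of the free, non-chelated 4-OH, chosen so that the later cyclisation substrate carries no acidic 7-phenol and no 7-phenoxide. The chelated 2-OH stays free. No stereocentre.

**Step 5**
Reactants: 8; 9 2-methyl-2-butene
Product: 10 1-[2-hydroxy-4-(methoxymethoxy)-3-(3-methylbut-2-en-1-yl)phenyl]ethanone
Conditions: Grubbs II (5 mol %), 2-methyl-2-butene (20 equiv), 1,4-benzoquinone (10 mol %), CH2Cl2, 40 °C, 12 h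
Reagents that add atoms: 2-methyl-2-butene (9), CC=C(C)C
Why: olefin cross-metathesis converts the terminal allyl group into a prenyl group, with propene lost as gas. Benzoquinone suppresses Ru–H isomerisation of the allyl group. No stereocentre.

**Step 6**
Reactants: 11 4-bromophenol; 4 allyl bromide
Product: 12 1-(allyloxy)-4-bromobenzene
Conditions: K2CO3, acetone, reflux, 12 h
Reagents that add atoms: allyl bromide (4), C=CCBr
Why: Williamson etherification of the phenol. No stereocentre.

**Step 7**
Reactants: 12
Product: 13 2-allyl-4-bromophenol
Conditions: PhNEt2, reflux (~215 °C), 4 h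
Reagents that add atoms: none
Why: Claisen rearrangement to the free ortho position; the para position is blocked by Br.

**Step 8**
Reactants: 13; 4 allyl bromide
Product: 14 2-allyl-1-(allyloxy)-4-bromobenzene
Conditions: K2CO3, acetone, reflux, 12 h
Reagents that add atoms: allyl bromide (4), C=CCBr
Why: a second O-allylation prepares the second Claisen rearrangement.

**Step 9**
Reactants: 14
Product: 15 2,6-diallyl-4-bromophenol
Conditions: PhNEt2, reflux, 4 h
Reagents that add atoms: none
Why: Claisen rearrangement into the remaining ortho position.

**Step 10**
Reactants: 15; 9 2-methyl-2-butene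
Product: 16 4-bromo-2,6-bis(3-methylbut-2-en-1-yl)phenol
Conditions: Hoveyda–Grubbs II (5 mol %), 2-methyl-2-butene (40 equiv), 1,4-benzoquinone (10 mol %), CH2Cl2, 40 °C, 16 h
Reagents that add atoms: 2-methyl-2-butene (9), CC=C(C)C
Why: double cross-metathesis gives the two prenyl groups; the aryl bromide and free phenol are tolerated. No stereocentre.

**Step 11**
Reactants: 16; 17 N,N-dimethylformamide (DMF)
Product: 18 4-hydroxy-3,5-bis(3-methylbut-2-en-1-yl)benzaldehyde
Conditions: KH, THF, 0 °C; then t-BuLi (2.2 equiv), –78 °C; then DMF; NH4Cl(aq)
Reagents that add atoms: DMF (17), CN(C)C=O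
Why: the phenol is first deprotonated in situ, then Br/Li exchange followed by a Bouveault formylation gives the aldehyde. Exchange at –78 °C is much faster than deprotonation of the prenyl CH2.

**Step 12**
Reactants: 10; 18
Product: 19 (E)-2'-hydroxy-4'-(methoxymethoxy)-3,3',5-tris(3-methylbut-2-en-1-yl)-4-hydroxychalcone (the 4-OH is on the B ring)
Conditions: KOH (5 equiv), EtOH/H2O, 45 °C, 48 h; then cold 1 M HCl to pH 5
Reagents that add atoms: none
Why: Claisen–Schmidt aldol condensation joins the two fragments. Dehydration gives the E-enone, and the stable 2'-phenoxide of the chalcone disfavours spontaneous racemic cyclisation in base. Any racemic flavanone formed is removed by chromatography.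

**Step 13**
Reactants: 19
Product: 20 (2S)-7-(methoxymethoxy)-4',7-... i.e. (S)-4'-hydroxy-7-(methoxymethoxy)-3',5',8-tris(3-methylbut-2-en-1-yl)flavanone
Conditions: quinidine- or quinine-derived squaramide catalyst (10 mol %, whichever delivers (2S)-20), toluene, 10 °C, 3 d
Reagents that add atoms: none
Why: intramolecular oxa-Michael addition (6-endo-trig). The quinuclidine nitrogen orients and deprotonates the 2'-OH while the squaramide N–H groups bind the enone carbonyl. The phenoxide then adds to one enantiotopic face of the β-carbon, setting C2 as (S). Low temperature and stopping at high conversion limit retro-Michael erosion of ee.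

**Step 14**
Reactants: 20
Product: 21 sophoranone, (2S)-7,4'-dihydroxy-3',5',8-tris(3-methylbut-2-en-1-yl)flavanone
Conditions: 3 M HCl(aq)/MeOH (1:6), 40 °C, 6 h
Reagents that add atoms: none
Why: acid hydrolysis of the aryl MOM acetal. C2 is not involved, and no base is present to open the flavanone, so the stereocentre is retained; the prenyl groups tolerate dilute HCl at this temperature.

## Checks performed
- Target SMILES re-read: a 7-OH, 8-prenyl flavanone with a 4'-OH flanked by 3',5'-diprenyl groups. The stereocentre is [C@@H] with neighbour order (aryl, H, O, CH2), which is CIP (S).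
- Steps 13 and 14 deliver exactly this structure.
- Formula balance: 19 and 20 are both C32H40O5, and 21 is C30H36O4, the formula of sophoranone.
- The only stereocentre, C2, is created in step 13 and is untouched in step 14.
- Protecting-group and functional-group survival:
  - The MOM ether survives the base in step 12 and the catalysis in step 13.
  - The prenyl groups and the free phenols survive steps 10–14.
  - The allyl-to-prenyl cross-metatheses are run before any chiral material exists.

## Compound list
1 | resorcinol | Oc1cccc(O)c1 | starting material
2 | acetic acid | CC(=O)O | starting material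
3 | 2,4-dihydroxyacetophenone | CC(=O)c1ccc(O)cc1O | intermediate
4 | allyl bromide | C=CCBr | starting material
5 | 4-allyloxy-2-hydroxyacetophenone | CC(=O)c1ccc(OCC=C)cc1O | intermediate
6 | 3-allyl-2,4-dihydroxyacetophenone | CC(=O)c1ccc(O)c(CC=C)c1O | intermediate
7 | chloromethyl methyl ether (MOMCl) | COCCl | starting material
8 | 1-[3-allyl-2-hydroxy-4-(methoxymethoxy)phenyl]ethanone | CC(=O)c1ccc(OCOC)c(CC=C)c1O | intermediate
9 | 2-methyl-2-butene | CC=C(C)C | starting material
10 | 1-[2-hydroxy-4-(methoxymethoxy)-3-prenylphenyl]ethanone | CC(=O)c1ccc(OCOC)c(CC=C(C)C)c1O | intermediate (A-ring fragment)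
11 | 4-bromophenol | Oc1ccc(Br)cc1 | starting material
12 | 1-(allyloxy)-4-bromobenzene | C=CCOc1ccc(Br)cc1 | intermediate
13 | 2-allyl-4-bromophenol | C=CCc1cc(Br)ccc1O | intermediate
14 | 2-allyl-1-(allyloxy)-4-bromobenzene | C=CCOc1ccc(Br)cc1CC=C | intermediate
15 | 2,6-diallyl-4-bromophenol | C=CCc1cc(Br)cc(CC=C)c1O | intermediate
16 | 4-bromo-2,6-diprenylphenol | CC(C)=CCc1cc(Br)cc(CC=C(C)C)c1O | intermediate
17 | N,N-dimethylformamide | CN(C)C=O | starting material
18 | 4-hydroxy-3,5-diprenylbenzaldehyde | CC(C)=CCc1cc(C=O)cc(CC=C(C)C)c1O | intermediate (B-ring fragment)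
19 | (E)-chalcone, 4-hydroxy-3,5-diprenylphenyl enone with 2'-hydroxy-4'-OMOM-3'-prenylphenyl ketone | CC(C)=CCc1cc(/C=C/C(=O)c2ccc(OCOC)c(CC=C(C)C)c2O)cc(CC=C(C)C)c1O | intermediate
20 | (2S)-7-OMOM flavanone | CC(C)=CCc1cc([C@@H]2CC(=O)c3ccc(OCOC)c(CC=C(C)C)c3O2)cc(CC=C(C)C)c1O | intermediate
21 | sophoranone | CC(C)=CCc1cc([C@@H]2CC(=O)c3ccc(O)c(CC=C(C)C)c3O2)cc(CC=C(C)C)c1O | target

## Totals
- Total steps: 14.
- Longest linear sequence: 9 steps, from 4-bromophenol through steps 6–14.
- The A-ring branch (steps 1–5) has 5 steps.

## Three steps most likely to fail
1. **Step 13 (enantioselective oxa-Michael).** The reaction is reversible, and the electron-rich 4-hydroxyaryl enone is a poor acceptor, so conversion may be low or ee may erode. Fallback: make racemic flavanone 20 by Et3N- or KOH-mediated cyclisation of 19, resolve it by preparative chiral-phase HPLC, and recycle the (R)-enantiomer by base-induced ring-opening back to 19.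
2. **Step 10 (double cross-metathesis of 15).** Ru–H isomerisation of the allyl groups to propenyl, or chelation of Ru by the free phenol, could give mixtures. Fallback: drop the allyl-to-prenyl strategy and prepare the 2,6-diprenylphenol by directed ortho-lithiation of an aryl O-carbamate with s-BuLi/TMEDA, trapping twice with prenyl bromide under CuI catalysis.
3. **Step 12 (Claisen–Schmidt with the phenoxide aldehyde 18).** The para-phenoxide deactivates the aldehyde, so conversion may be low or retro-aldol products may form. Fallback: change the coupling to a Mizoroki–Heck reaction between aryl bromide 16 (as its MOM ether) and the 2'-hydroxy-3'-prenyl-4'-OMOM aryl vinyl ketone, which forms the same enone C=C bond without an aldehyde.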